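**Plan**

Numbering (longipinane): C1 ketone, C2=C3(Me), cyclobutane C4–C5–C11–C10 (Me on C10), C6 gem-dimethyl, C7 O-angeloyl, C8 H2, C9 O-tigloyl. Ring A = C1–C2–C3–C4–C5–C11; ring B = the ring through C4–C5–(C6)–C7–C8–C9–C10.
Retrosynthesis cuts, in order: the two ester C–O bonds; C6 out of the seven-membered ring B (C5–C6 and C6–C7 cut, C5 rejoined to C7), leaving a six-membered C7 ketone in a 6-6-4 tricycle; the cyclobutane bond C10–C11; the Diels–Alder bonds C4–C10 and C5–C7.
Forward: a Diels–Alder reaction gives cis-fused rings A and B, an enolate/epoxide closure adds the cyclobutane, a semipinacol 1,2-shift inserts C6 and enlarges ring B from six to seven members, then the ring A enone and the two esters are completed.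
Enabling feature: C7 is a carbonyl-level carbon between the gem-dimethyl carbon C6 and the cyclobutane methine C5, so a Me2C unit added to a C7 ketone can be driven into the C5–C7 bond. This one event makes the bicyclo[4.1.1]octane ring, the C6 quaternary centre and the C7 carbonyl that later becomes the anti carbinol.
Stereochemistry: C4 and C5 from the catalyst-controlled Diels–Alder reaction (C10 and C11 follow from the cis fusion and the invertive ring closure), C9 from a CBS reduction, C7 from an anti-selective Evans–Tishchenko reduction that also delivers the tiglate.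

Key step: step 15

Remark: the C3 (Me, OMe) centre, the C10 centre of the bicyclic intermediates and the C7 carbinol of 22 are written as the expected epimers; all three are erased later, so their configuration does not matter.

**Route**

Step 1
Reactants: 1 4-methylphenol
Product: 2 4-methoxy-4-methylcyclohexa-2,5-dien-1-one
Conditions: PhI(OAc)2, MeOH, 0 °C
Reagents that add atoms: methanol, CO
Why: Oxidative dearomatisation of the para-alkylphenol by the hypervalent iodine reagent, with capture of the phenoxenium ion at C4 by methanol, should give the 4,4-disubstituted dienone.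

Step 2
Reactants: 3 1,1-dimethoxyethene; 4 propanoyl chloride
Product: 5 1,1-dimethoxypent-1-en-3-one
Conditions: pyridine, Et2O, 0 → 23 °C
Reagents that add atoms: none
Why: C-Acylation of the nucleophilic ketene acetal by the acid chloride and loss of HCl should give the acylketene acetal, pyridine being too weak a base to form methylketene.

Step 3
Reactants: 5 1,1-dimethoxypent-1-en-3-one
Product: 6 (3Z)-1,1-dimethoxy-3-(trimethylsilyloxy)penta-1,3-diene
Conditions: TMSOTf, Et3N, Et2O, 0 °C
Reagents that add atoms: trimethylsilyl trifluoromethanesulfonate, C[Si](C)(C)OS(=O)(=O)C(F)(F)F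
Why: Soft enolisation (O-silylation, then deprotonation of the ethyl CH2) should give the 1,1-dialkoxy-3-silyloxy diene as the Z silyl enol ether, which places the methyl group outside in the s-cis diene.

Step 4
Reactants: 2 4-methoxy-4-methylcyclohexa-2,5-dien-1-one; 6 (3Z)-1,1-dimethoxy-3-(trimethylsilyloxy)penta-1,3-diene
Product: 7 cis-fused cycloadduct (C11 enone; C7 dimethyl ketal; C9 silyl enol ether; C3 Me/OMe; C10 H/Me)
Conditions: (S)-o-tolyl oxazaborolidinium triflimide (0.2 equiv), CH2Cl2, −78 °C, neutral work-up
Reagents that add atoms: none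
Why: Lewis-acid-catalysed endo Diels–Alder reaction (in the limit a Mukaiyama–Michael addition followed by ring closure) in which the nucleophilic diene terminus C10 bonds to the enone β-carbon C4 and the ketene-acetal carbon C7 to the α-carbon C5; the chiral cation bound to the dienone carbonyl selects one of the two enantiotopic enone units and its face, which sets C4 and C5 cis, and the diene should add syn to the methoxy group on C3.

Step 5
Reactants: 7 cis-fused cycloadduct
Product: 9 C11 allylic alcohol carrying the ring B vinylogous ester C9(=O)–C8H=C7(OMe), via reduced cycloadduct 8 (not isolated)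
Conditions: NaBH4, CeCl3·7H2O, MeOH, −78 °C; then 0.1 M HCl, THF, 0 °C
Reagents that add atoms: none
Why: Luche 1,2-reduction of the C11 enone carbonyl is done before the masked 1,3-dicarbonyl is unveiled, so that H5 never lies between two carbonyls; the acid work-up then hydrolyses the silyl enol ether and expels methanol to give the vinylogous ester (the carbinol configuration is of no consequence).

Step 6
Reactants: 9 C11 allylic alcohol
Product: 10 cis-fused C11=C1 alkene (C2 now CH2)
Conditions: 2-nitrobenzenesulfonylhydrazide, PPh3, DEAD, THF, −30 → 23 °C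
Reagents that add atoms: none
Why: Mitsunobu displacement of the C11 alcohol by the sulfonylhydrazide nitrogen, loss of the sulfinic acid to the monoalkyl diazene and retro-ene extrusion of N2 should deliver hydrogen to C2 and move the alkene to C11=C1 (reductive 1,3-transposition of an allylic alcohol).

Step 7
Reactants: 10 cis-fused C11=C1 alkene
Product: 11 C1–C11 epoxide (oxygen on the convex face, cis to H4 and H5)
Conditions: mCPBA, CH2Cl2, 0 °C
Reagents that add atoms: 3-chloroperoxybenzoic acid, O=C(OO)c1cccc(Cl)c1
Why: Prilezhaev epoxidation of the only isolated alkene (the push–pull enol ether alkene is deactivated) from the convex face of the cis-fused bicycle should place the oxygen anti to the later approach of C10.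

Step 8
Reactants: 11 C1–C11 epoxide
Product: 13 tricyclic vinylogous ester (cyclobutane C4–C5–C11–C10 closed; C1–OTBS), via lithium alkoxide 12 (not isolated)
Conditions: LiN(iPr)2, THF, −78 → 23 °C; then TBSOTf, −78 → 0 °C
Reagents that add atoms: tert-butyldimethylsilyl trifluoromethanesulfonate, CC(C)(C)[Si](C)(C)OS(=O)(=O)C(F)(F)F
Why: Kinetic α'-deprotonation of the vinylogous ester at C10 (Stork–Danheiser regiochemistry, C8 being vinylic) and 4-exo-tet opening of the epoxide at C11 with inversion, favoured over the 5-endo attack at C1, should close the cyclobutane and set the quaternary C10 and C11, since the enolate can reach C11 only from the concave face; the C1 alkoxide is silylated in the flask.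

Step 9
Reactants: 13 tricyclic vinylogous ester
Product: 14 C9 ketone with C7 masked as 1,3-dithiane
Conditions: HS(CH2)3SH, TsOH·H2O (0.1 equiv), CH2Cl2, 23 °C
Reagents that add atoms: propane-1,3-dithiol, SCCCS
Why: Acid-catalysed addition–elimination of the dithiol at C7 of the vinylogous ester followed by thioketalisation should give the β-keto dithiane, which masks C7 and leaves C9 as a saturated ketone between the quaternary C10 and a methylene.

Step 10
Reactants: 14 C9 ketone C7 dithiane
Product: 15 (9R)-alcohol
Conditions: (S)-2-methyl-CBS-oxazaborolidine (0.2 equiv), BH3·SMe2, THF, −20 °C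
Reagents that add atoms: none
Why: CBS reduction with the quaternary C10 as the large and the C8 methylene as the small substituent should give the 9R carbinol under reagent control, which is needed because the two carbonyl faces differ only through remote ring A substituents.

Step 11
Reactants: 15 (9R)-alcohol
Product: 16 C9 TIPS ether
Conditions: TIPSOTf, 2,6-lutidine, CH2Cl2, 0 → 23 °C
Reagents that add atoms: triisopropylsilyl trifluoromethanesulfonate, CC(C)[Si](C(C)C)(C(C)C)OS(=O)(=O)C(F)(F)F
Why: Silylation with the silyl triflate protects the hindered neopentyl C9 hydroxyl, which would otherwise trap the C6 cation equivalent of step 15 as a tetrahydrofuran.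

Step 12
Reactants: 16 C9 TIPS ether
Product: 17 six-membered C7 ketone (6-6-4 tricycle; C9–OTIPS; C1–OTBS)
Conditions: MeI, CaCO3, MeCN/H2O, 45 °C
Reagents that add atoms: water, O
Why: S-Methylation of the dithiane and hydrolysis of the sulfonium ion should release the C7 ketone under nearly neutral conditions that both silyl ethers and the tertiary methyl ether tolerate.

Step 13
Reactants: 18 acetone; 19 benzeneselenol
Product: 20 2,2-bis(phenylselanyl)propane
Conditions: 19 (2.1 equiv in all), ZnCl2 (0.5 equiv), 4 Å molecular sieves, CH2Cl2, 23 °C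
Reagents that add atoms: benzeneselenol (the second equivalent), [SeH]c1ccccc1
Why: Lewis-acid-catalysed selenoacetalisation: the first equivalent of the selenol adds to the carbonyl to give the hemiselenoacetal, loss of water gives the selenium-stabilised cation, and the second equivalent of the selenol captures it.

Step 14
Reactants: 17 six-membered C7 ketone; 20 2,2-bis(phenylselanyl)propane
Product: 22 β-hydroxy selenide (C7 carbinol bearing the CMe2SePh group), via 2-lithio-2-(phenylselanyl)propane 21 (not isolated)
Conditions: 20, n-BuLi, THF, −78 °C; then 17, −78 °C; H2O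
Reagents that add atoms: none
Why: Selenium–lithium exchange gives the α-selenoalkyllithium, a weakly basic tertiary carbanion equivalent that should add to the C7 ketone faster than it enolises it towards C8; the carbinol configuration is irrelevant.

Step 15
Reactants: 22 β-hydroxy selenide
Product: 23 ring-enlarged C7 ketone (longipinane skeleton; C6 gem-dimethyl; C9–OTIPS; C1–OTBS)
Conditions: AgBF4, neutral Al2O3, CH2Cl2, 23 °C
Reagents that add atoms: none
Why: AgBF4 binds the selenium of 22 and makes PhSe a leaving group on C6; as the C6–Se bond ionises, the antiperiplanar ring bond C5–C7 shifts from C7 to C6 while the C7 hydroxyl collapses to the carbonyl (semipinacol rearrangement of a β-hydroxy selenide, the closest known type being a Tiffeneau–Demjanov ring enlargement). No ring is closed by a cyclisation: the six-membered ring B (C4–C5–C7–C8–C9–C10) becomes the seven-membered ring C4–C5–C6–C7–C8–C9–C10 by insertion of C6, and the bicyclo[3.1.1]heptane unit relaxes to a bicyclo[4.1.1]octane. C6 becomes the gem-dimethyl quaternary carbon and is not stereogenic, C5 migrates with retention, and both C7 epimers of 22 converge because C7 returns to sp2, so no stereocentre is made or lost. The step needs regioselective migration of C5 over C8: C5 is a secondary carbon and the better migrating group, whereas C8 is a methylene deactivated inductively by the C9 silyloxy group. The fully substituted selenium-bearing carbon should favour rearrangement over epoxide closure, and the alumina buffers the acid so that the silyl ethers and the tertiary methyl ether survive.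

Step 16
Reactants: 23 ring-enlarged C7 ketone
Product: 24 C1 alcohol
Conditions: CSA (0.1 equiv), MeOH/CH2Cl2, 0 °C
Reagents that add atoms: none
Why: Acid-catalysed methanolysis should remove the less hindered secondary TBS ether at C1 while the bulkier TIPS ether on the neopentyl C9 oxygen stays.

Step 17
Reactants: 24 C1 alcohol
Product: 26 longipin-2-ene-1,7-dione 9-TIPS ether, via β-methoxy diketone 25 (not isolated)
Conditions: Dess–Martin periodinane, CH2Cl2, 23 °C; then DBU, 23 °C
Reagents that add atoms: none
Why: Oxidation of the C1 carbinol gives a β-methoxy ketone whose E1cB loss of methoxide from C3 (C11 is a bridgehead and cannot enolise) should give the conjugated C2=C3 enone without a carbocation next to the cyclobutane.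

Step 18
Reactants: 26 longipin-2-ene-1,7-dione 9-TIPS ether
Product: 27 (9R)-9-hydroxylongipin-2-ene-1,7-dione
Conditions: HF·pyridine, THF, 0 → 23 °C
Reagents that add atoms: none
Why: Fluoride-mediated desilylation under buffered acidic conditions should free the C9 hydroxyl without retro-aldol cleavage or β-elimination of the β-hydroxy ketone.

Step 19
Reactants: 27 (9R)-9-hydroxylongipin-2-ene-1,7-dione; 28 (E)-2-methylbut-2-enal
Product: 29 (7R,9R)-7-hydroxy-9-tigloyloxylongipin-2-en-1-one
Conditions: SmI2 (0.3 equiv), 28 (6 equiv), THF, −10 °C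
Reagents that add atoms: none
Why: Evans–Tishchenko reduction: the C9 hydroxyl forms a hemiacetal with the aldehyde, samarium chelates the hemiacetal oxygen and the C7 carbonyl in a six-membered transition state, and the hemiacetal hydride is delivered to C7 on the face of the C9 oxygen, so the new C7 hydroxyl should be anti (7R), only the β-hydroxy ketone carbonyl is reduced (not the C1 enone), and the oxidised aldehyde stays on O9 as the tiglate.

Step 20
Reactants: 29 (7R,9R)-7-hydroxy-9-tigloyloxylongipin-2-en-1-one; 30 angelic acid
Product: 32 (7R,9R)-7-angeloyloxy-9-tigloyloxylongipin-2-en-1-one (target), via angelic 2,4,6-trichlorobenzoic anhydride 31 (not isolated)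
Conditions: 30, 2,4,6-trichlorobenzoyl chloride, Et3N, toluene, 23 °C; then 29, toluene, 80 °C
Reagents that add atoms: none
Why: Yamaguchi-type acylation through the mixed anhydride without a nucleophilic amine catalyst, conditions under which the Z double bond of the angelate should not isomerise to the tiglate and the C9 ester should not migrate.

**Compound list**

1 | 4-methylphenol (p-cresol) | Cc1ccc(O)cc1 | starting material
2 | 4-methoxy-4-methylcyclohexa-2,5-dien-1-one | COC1(C)C=CC(=O)C=C1 | intermediate
3 | 1,1-dimethoxyethene | C=C(OC)OC | starting material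
4 | propanoyl chloride | CCC(Cl)=O | starting material
5 | 1,1-dimethoxypent-1-en-3-one | CCC(=O)C=C(OC)OC | intermediate
6 | (3Z)-1,1-dimethoxy-3-(trimethylsilyloxy)penta-1,3-diene | COC(OC)=C/C(O[Si](C)(C)C)=C/C | intermediate
7 | cis-fused cycloadduct: 4,8,8-trimethoxy-4,5-dimethyl-6-(trimethylsilyloxy)-4a,5,8,8a-tetrahydronaphthalen-1(4H)-one, H4 and H5 (longipinane numbering) cis, OMe on C3 cis to the C4–C10 bond | COC1(OC)C=C(O[Si](C)(C)C)[C@@H](C)[C@H]2[C@@](C)(OC)C=CC(=O)[C@@H]12 | intermediate
8 | reduced cycloadduct: C11 carbinol of 7 (not isolated) | COC1(OC)C=C(O[Si](C)(C)C)[C@@H](C)[C@H]2[C@@](C)(OC)C=C[C@@H](O)[C@@H]12 | intermediate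
9 | C11 allylic alcohol with ring B vinylogous ester C9(=O)–C8H=C7(OMe), cis-fused | COC1=CC(=O)[C@@H](C)[C@H]2[C@@](C)(OC)C=C[C@@H](O)[C@@H]12 | intermediate
10 | cis-fused C11=C1 alkene (C2 methylene, C3 Me/OMe, ring B vinylogous ester) | COC1=CC(=O)[C@@H](C)[C@H]2[C@@](C)(OC)CC=C[C@@H]12 | intermediate
11 | C1–C11 epoxide of 10, oxygen on the convex face (cis to H4 and H5) | COC1=CC(=O)[C@@H](C)[C@H]2[C@@](C)(OC)C[C@@H]3O[C@@H]3[C@@H]12 | intermediate
12 | lithium C1 alkoxide of the 6-6-4 tricyclic vinylogous ester (not isolated) | [Li+].COC1=CC(=O)[C@@]2(C)[C@@H]3[C@@H]([O-])C[C@](C)(OC)[C@H]2[C@@H]31 | intermediate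
13 | 6-6-4 tricyclic vinylogous ester: cyclobutane C4–C5–C11–C10, C7(OMe)=C8H–C9(=O) bridge between C5 and C10, C1–OTBS, C3 Me/OMe | COC1=CC(=O)[C@@]2(C)[C@@H]3[C@@H](O[Si](C)(C)C(C)(C)C)C[C@](C)(OC)[C@H]2[C@@H]31 | intermediate
14 | C9 ketone with C7 as spiro-1,3-dithiane | S1CCCSC12CC(=O)[C@@]3(C)[C@@H]4[C@@H](O[Si](C)(C)C(C)(C)C)C[C@](C)(OC)[C@H]3[C@@H]42 | intermediate
15 | (9R)-alcohol of 14 | S1CCCSC12C[C@@H](O)[C@@]3(C)[C@@H]4[C@@H](O[Si](C)(C)C(C)(C)C)C[C@](C)(OC)[C@H]3[C@@H]42 | intermediate
16 | C9 TIPS ether of 15 | S1CCCSC12C[C@@H](O[Si](C(C)C)(C(C)C)C(C)C)[C@@]3(C)[C@@H]4[C@@H](O[Si](C)(C)C(C)(C)C)C[C@](C)(OC)[C@H]3[C@@H]42 | intermediate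
17 | six-membered C7 ketone of the 6-6-4 tricycle (C9–OTIPS, C1–OTBS, C3 Me/OMe) | O=C1C[C@@H](O[Si](C(C)C)(C(C)C)C(C)C)[C@@]2(C)[C@@H]3[C@@H](O[Si](C)(C)C(C)(C)C)C[C@](C)(OC)[C@H]2[C@@H]31 | intermediate
18 | acetone | CC(C)=O | starting material
19 | benzeneselenol | [SeH]c1ccccc1 | starting material
20 | 2,2-bis(phenylselanyl)propane | CC(C)([Se]c1ccccc1)[Se]c1ccccc1 | intermediate
21 | 2-lithio-2-(phenylselanyl)propane (not isolated) | [Li]C(C)(C)[Se]c1ccccc1 | intermediate
22 | β-hydroxy selenide: C7 tertiary carbinol of 17 bearing CMe2SePh (either C7 epimer) | OC1(C(C)(C)[Se]c2ccccc2)C[C@@H](O[Si](C(C)C)(C(C)C)C(C)C)[C@@]3(C)[C@@H]4[C@@H](O[Si](C)(C)C(C)(C)C)C[C@](C)(OC)[C@H]3[C@@H]41 | intermediate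
23 | ring-enlarged longipinan-7-one (C6 gem-dimethyl, C9–OTIPS, C1–OTBS, C3 Me/OMe) | O=C1C[C@@H](O[Si](C(C)C)(C(C)C)C(C)C)[C@@]2(C)[C@@H]3[C@@H](O[Si](C)(C)C(C)(C)C)C[C@](C)(OC)[C@H]2[C@@H]3C1(C)C | intermediate
24 | C1 alcohol of 23 | O=C1C[C@@H](O[Si](C(C)C)(C(C)C)C(C)C)[C@@]2(C)[C@@H]3[C@@H](O)C[C@](C)(OC)[C@H]2[C@@H]3C1(C)C | intermediate
25 | 3-methoxylongipinane-1,7-dione 9-TIPS ether (not isolated) | O=C1C[C@@H](O[Si](C(C)C)(C(C)C)C(C)C)[C@@]2(C)[C@@H]3C(=O)C[C@](C)(OC)[C@H]2[C@@H]3C1(C)C | intermediate
26 | longipin-2-ene-1,7-dione 9-TIPS ether | O=C1C[C@@H](O[Si](C(C)C)(C(C)C)C(C)C)[C@@]2(C)[C@@H]3C(=O)C=C(C)[C@H]2[C@@H]3C1(C)C | intermediate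
27 | (9R)-9-hydroxylongipin-2-ene-1,7-dione | O=C1C[C@@H](O)[C@@]2(C)[C@@H]3C(=O)C=C(C)[C@H]2[C@@H]3C1(C)C | intermediate
28 | (E)-2-methylbut-2-enal (tiglic aldehyde) | C/C=C(\C)C=O | starting material
29 | (7R,9R)-7-hydroxy-9-tigloyloxylongipin-2-en-1-one | O[C@@H]1C[C@@H](OC(=O)/C(C)=C/C)[C@@]2(C)[C@@H]3C(=O)C=C(C)[C@H]2[C@@H]3C1(C)C | intermediate
30 | angelic acid, (Z)-2-methylbut-2-enoic acid | C/C=C(/C)C(=O)O | starting material
31 | angelic 2,4,6-trichlorobenzoic anhydride (not isolated) | C/C=C(/C)C(=O)OC(=O)c1c(Cl)cc(Cl)cc1Cl | intermediate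
32 | (7R,9R)-7-angeloyloxy-9-tigloyloxylongipin-2-en-1-one | C/C=C(/C)C(=O)O[C@@H]1C[C@@H](OC(=O)/C(C)=C/C)[C@@]2(C)[C@@H]3C(=O)C=C(C)[C@H]2[C@@H]3C1(C)C | target

**Step count and risks**

Total step count: 20. Longest linear sequence: 18 steps (steps 2–12 and 14–20).

Steps most likely to fail:

Step 4. The bond to C4 must form next to the quaternary C3, the ketene-acetal diene may be destroyed by the Lewis acid, and the catalyst may give poor selection between the two enone units and their faces. Fallback: 2 and 6 are heated without catalyst in toluene at 80 °C. This gives the racemic cycloadduct, that is 7 together with its mirror image, the ent-cycloadduct F1. Reduction and acid work-up as in step 5 give 9 together with its mirror image, the ent-allylic alcohol F3, formed through the ent-reduced cycloadduct F2. Acylation with vinyl acetate and the lipase from Burkholderia cepacia in MTBE then esterifies one enantiomer, written here for the unwanted one, giving the ent-allylic acetate F4. Unreacted 9 is separated and the route is rejoined at 9; if the enzyme prefers the wanted enantiomer, its acetate is methanolysed to 9.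

Step 8. Deprotonation at C5 with β-elimination of the epoxide, or a 4-exo opening that is too slow, may outrun cyclobutane formation. Fallback from 10: OsO4 (catalytic) with N-methylmorpholine N-oxide should dihydroxylate the C11=C1 alkene from the convex face to the cis-diol F5. SOCl2/Et3N gives the cyclic sulfite F6, and RuCl3 (catalytic)/NaIO4 the cyclic sulfate F7, a much stronger electrophile than the epoxide. LiN(iPr)2 then closes the cyclobutane by the same α'-enolate attack at C11 and gives the lithium sulfate monoester F8. Dilute H2SO4 in wet THF cleaves it to the free C1 alcohol F9, which is silylated with TBSOTf/2,6-lutidine and rejoins the route at 13.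

Step 15. Epoxide closure by the C7 oxygen, elimination of the selenium group, or migration of the C8 methylene may compete with the wanted 1,2-shift of C5. Fallback from 17: isopropenylmagnesium bromide with CeCl3 in THF at −78 °C gives the isopropenyl carbinol F10. A hydrogen-atom-transfer-initiated semipinacol rearrangement (Co(salen) with divalent cobalt as catalyst, PhSiH3, N-fluoro-2,4,6-trimethylpyridinium triflate, acetone, 0 °C) then generates the electron-deficient C6 from the alkene, with no selenium and no free alkoxide. The same shift of C5 should deliver 23, where the route is rejoined.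

Further compounds
F1 | step 4 | ent-cycloadduct (mirror image of 7) | COC1(OC)C=C(O[Si](C)(C)C)[C@H](C)[C@@H]2[C@](C)(OC)C=CC(=O)[C@H]12
F2 | step 4 | ent-reduced cycloadduct (mirror image of 8, not isolated) | COC1(OC)C=C(O[Si](C)(C)C)[C@H](C)[C@@H]2[C@](C)(OC)C=C[C@H](O)[C@H]12
F3 | step 4 | ent-allylic alcohol (mirror image of 9) | COC1=CC(=O)[C@H](C)[C@@H]2[C@](C)(OC)C=C[C@H](O)[C@H]12
F4 | step 4 | ent-allylic acetate (acetate of F3) | COC1=CC(=O)[C@H](C)[C@@H]2[C@](C)(OC)C=C[C@H](OC(C)=O)[C@H]12
F5 | step 8 | C1,C11 cis-diol of 10 (both hydroxyls on the convex face) | COC1=CC(=O)[C@@H](C)[C@H]2[C@@](C)(OC)C[C@H](O)[C@H](O)[C@@H]12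
F6 | step 8 | C1,C11 cyclic sulfite | COC1=CC(=O)[C@@H](C)[C@H]2[C@@](C)(OC)C[C@@H]3OS(=O)O[C@@H]3[C@@H]12
F7 | step 8 | C1,C11 cyclic sulfate | COC1=CC(=O)[C@@H](C)[C@H]2[C@@](C)(OC)C[C@@H]3OS(=O)(=O)O[C@@H]3[C@@H]12
F8 | step 8 | lithium C1 sulfate monoester of the 6-6-4 tricyclic vinylogous ester | [Li+].COC1=CC(=O)[C@@]2(C)[C@@H]3[C@@H](OS(=O)(=O)[O-])C[C@](C)(OC)[C@H]2[C@@H]31
F9 | step 8 | free C1 alcohol of the 6-6-4 tricyclic vinylogous ester | COC1=CC(=O)[C@@]2(C)[C@@H]3[C@@H](O)C[C@](C)(OC)[C@H]2[C@@H]31
F10 | step 15 | isopropenyl carbinol: C7 tertiary alcohol of 17 bearing a prop-1-en-2-yl group (either C7 epimer) | C=C(C)C1(O)C[C@@H](O[Si](C(C)C)(C(C)C)C(C)C)[C@@]2(C)[C@@H]3[C@@H](O[Si](C)(C)C(C)(C)C)C[C@](C)(OC)[C@H]2[C@@H]31
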